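Plan
- Numbering: chroman (O1, C2, C3, C4, C4a–C8a); ring A = benzo ring, ring B = pendant aryl (primed atoms), ring C = pyran ring.
- Cuts: the Si–O bonds and a helper oxygen on C4 last; then C2–C3 of ring C, back to an O1-methyl ether and a diazo group on C3 next to a C4 ketone; then C3–C1' (ketone α-arylation); then the C8 side chain (aryl–alkyne coupling) and the ring B 1,1-dimethylallyl group (aromatic Claisen).
- Forward: ring A ketone 8 and ring B bromide 15 are made separately and joined at C3–C1'. The CH2 is diazotised, and ring C closes when the C3 rhodium carbenoid inserts into a C–H bond of the O1 methyl group, giving the isoflavanone.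
- Enabling feature: O1 sits on C8a, ortho to C4a, so with C4 as a carbonyl the O1-methyl hydrogens lie 1,6 to C3. C3 is flanked only by ring B and C4=O (no β-hydrogen, no 1,5 C–H), and the methoxy group is twisted out of the ring A plane by its two ortho neighbours (C4a acyl, C8 chain).
- Stereochemistry: C3 is set after ring closure by transfer hydrogenation under dynamic kinetic resolution with RuCl[(R,R)-TsDPEN](p-cymene), giving the (3R,4R)-cis alcohol. The C4 oxygen is then removed by ionic hydrogenation without touching C3, and fluoride frees the four hydroxyls.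

Key step: step 12

Assumption: 3-[(tert-butyldimethylsilyl)oxy]phenol is taken as a purchasable compound (otherwise one silylation from resorcinol); the target stereocentre C3 is R.

Step 1
Reactants: 1 1-(2,4-dihydroxyphenyl)ethan-1-one
Product: 2 1-(2,4-dihydroxy-3-iodophenyl)ethan-1-one
Conditions: I2, HIO3, EtOH–H2O, 40 °C
Reagents that add atoms: iodine, II; iodic acid, O=I(=O)O
Why: Electrophilic aromatic iodination (HIO3 as oxidant, so that all iodine is used) should go to C3, the carbon between the two hydroxyl groups, which the hydrogen-bonded 2-hydroxy ketone makes the most nucleophilic position.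

Step 2
Reactants: 2 1-(2,4-dihydroxy-3-iodophenyl)ethan-1-one
Product: 4 1-[4-(benzyloxy)-3-iodo-2-methoxyphenyl]ethan-1-one, via 4-O-benzyl ether 3 (not isolated)
Conditions: BnBr (1.0 equiv), K2CO3, DMF, rt; then MeI, 45 °C
Reagents that add atoms: benzyl bromide, BrCc1ccccc1; iodomethane, CI
Why: Williamson ether synthesis in two stages in one flask: the free 4-OH should be benzylated at room temperature, and the hydrogen-bonded, less reactive 2-OH is then methylated on warming, which installs the O-methyl carbon that later becomes C2.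

Step 3
Reactants: 4 1-[4-(benzyloxy)-3-iodo-2-methoxyphenyl]ethan-1-one; 5 2-methylbut-3-yn-2-ol
Product: 6 1-[4-(benzyloxy)-3-(3-hydroxy-3-methylbut-1-yn-1-yl)-2-methoxyphenyl]ethan-1-one
Conditions: PdCl2(PPh3)2 (cat.), CuI (cat.), Et3N–THF, 60 °C
Reagents that add atoms: none
Why: Sonogashira coupling of the aryl iodide with the terminal alkyne should install the whole C8 carbon chain; both ortho oxygens are capped, so no benzofuran can form.

Step 4
Reactants: 6 1-[4-(benzyloxy)-3-(3-hydroxy-3-methylbut-1-yn-1-yl)-2-methoxyphenyl]ethan-1-one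
Product: 7 1-[4-hydroxy-3-(3-hydroxy-3-methylbutyl)-2-methoxyphenyl]ethan-1-one
Conditions: H2 (1 atm), 10% Pd/C, EtOAc–EtOH, rt
Reagents that add atoms: none
Why: Heterogeneous catalytic hydrogenation should saturate the alkyne and at the same time hydrogenolyse the benzyl ether, while the electron-rich aryl ketone is kept under neutral conditions.

Step 5
Reactants: 7 1-[4-hydroxy-3-(3-hydroxy-3-methylbutyl)-2-methoxyphenyl]ethan-1-one
Product: 8 1-{4-[(tert-butyldimethylsilyl)oxy]-3-{3-[(tert-butyldimethylsilyl)oxy]-3-methylbutyl}-2-methoxyphenyl}ethan-1-one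
Conditions: TBSOTf, 2,6-lutidine, CH2Cl2, −78 to 0 °C
Reagents that add atoms: tert-butyldimethylsilyl trifluoromethanesulfonate, CC(C)(C)[Si](C)(C)OS(=O)(=O)C(F)(F)F
Why: Silylation with the silyl triflate (needed for the tertiary alcohol) should cap both hydroxyls in one operation, so that no O–H bond can intercept the carbenoid of step 12 and the final deprotection is a single fluoride step.

Step 6
Reactants: 9 3-[(tert-butyldimethylsilyl)oxy]phenol; 10 3-methylbut-2-en-1-ol
Product: 11 tert-butyldimethyl{3-[(3-methylbut-2-en-1-yl)oxy]phenoxy}silane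
Conditions: PPh3, DIAD, THF, 0 °C to rt
Reagents that add atoms: none
Why: Mitsunobu etherification should give the prenyl ether under neutral conditions, which avoids silyl transfer between phenoxides.

Step 7
Reactants: 11 tert-butyldimethyl{3-[(3-methylbut-2-en-1-yl)oxy]phenoxy}silane
Product: 13 5-[(tert-butyldimethylsilyl)oxy]-2-(2-methylbut-3-en-2-yl)phenol, via ortho-dienone 12 (not isolated)
Conditions: PhNEt2, 185 °C, sealed tube, argon
Reagents that add atoms: none
Why: Aromatic Claisen rearrangement: the [3,3] shift should deliver the 1,1-dimethylallyl group to the ortho carbon para to the silyloxy group (the other ortho carbon lies between two oxygens and is shielded by the TBS group), and the dienone then tautomerises to the phenol.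

Step 8
Reactants: 13 5-[(tert-butyldimethylsilyl)oxy]-2-(2-methylbut-3-en-2-yl)phenol
Product: 14 2,4-bis[(tert-butyldimethylsilyl)oxy]-1-(2-methylbut-3-en-2-yl)benzene
Conditions: TBSCl, imidazole, DMF, 40 °C
Reagents that add atoms: tert-butyldimethylsilyl chloride, CC(C)(C)[Si](C)(C)Cl
Why: Standard silylation of the hindered phenol, done promptly so that it cannot cyclise onto the neighbouring allyl group.

Step 9
Reactants: 14 2,4-bis[(tert-butyldimethylsilyl)oxy]-1-(2-methylbut-3-en-2-yl)benzene
Product: 15 1-bromo-2,4-bis[(tert-butyldimethylsilyl)oxy]-5-(2-methylbut-3-en-2-yl)benzene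
Conditions: NBS, MeCN, 0 °C, dark
Reagents that add atoms: N-bromosuccinimide, BrN1C(=O)CCC1=O
Why: Electrophilic aromatic bromination should occur at the one position that is para to one silyloxy group and ortho to the other without lying between two substituents, and the electron-rich arene should react much faster than the hindered monosubstituted alkene.

Step 10
Reactants: 8 1-{4-[(tert-butyldimethylsilyl)oxy]-3-{3-[(tert-butyldimethylsilyl)oxy]-3-methylbutyl}-2-methoxyphenyl}ethan-1-one; 15 1-bromo-2,4-bis[(tert-butyldimethylsilyl)oxy]-5-(2-methylbut-3-en-2-yl)benzene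
Product: 16 2-{2,4-bis[(tert-butyldimethylsilyl)oxy]-5-(2-methylbut-3-en-2-yl)phenyl}-1-{4-[(tert-butyldimethylsilyl)oxy]-3-{3-[(tert-butyldimethylsilyl)oxy]-3-methylbutyl}-2-methoxyphenyl}ethan-1-one
Conditions: Pd2(dba)3 (cat.), XPhos (2-dicyclohexylphosphino-2',4',6'-triisopropylbiphenyl), K3PO4, toluene, 90 °C
Reagents that add atoms: none
Why: Palladium-catalysed α-arylation of the methyl ketone (Buchwald–Hartwig type, zerovalent palladium with a bulky biaryl phosphine) should form the C3–C1' bond; the mild base K3PO4 spares the aryl silyl ethers and the ortho-silyloxy group of 15 disfavours a second arylation.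

Step 11
Reactants: 16 the deoxybenzoin of step 10
Product: 17 2-{2,4-bis[(tert-butyldimethylsilyl)oxy]-5-(2-methylbut-3-en-2-yl)phenyl}-1-{4-[(tert-butyldimethylsilyl)oxy]-3-{3-[(tert-butyldimethylsilyl)oxy]-3-methylbutyl}-2-methoxyphenyl}-2-diazoethan-1-one
Conditions: p-ABSA, DBU, MeCN, 0 °C to rt
Reagents that add atoms: 4-acetamidobenzenesulfonyl azide, CC(=O)Nc1ccc(cc1)S(=O)(=O)N=[N+]=[N-]
Why: Regitz diazo transfer onto the CH2 group that is activated by both the ketone and ring B, with an amidine base that leaves the silyl ethers intact.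

Step 12
Reactants: 17 the α-aryl-α-diazo ketone of step 11
Product: 18 rac-3-{2,4-bis[(tert-butyldimethylsilyl)oxy]-5-(2-methylbut-3-en-2-yl)phenyl}-7-[(tert-butyldimethylsilyl)oxy]-8-{3-[(tert-butyldimethylsilyl)oxy]-3-methylbutyl}chroman-4-one
Conditions: Rh2(OAc)4 (1 mol %), CH2Cl2, 40 °C, slow addition of 17 (final 0.005 M)
Reagents that add atoms: none
Why: Rh2(OAc)4 should convert 17, with loss of N2, into an aryl/acyl (donor/acceptor) rhodium carbenoid at C3, which takes up a hydrogen of the O1 methyl group and forms the C2–C3 bond in one concerted three-centre insertion event. The closest known reaction type is the intramolecular C–H insertion of 2-alkoxyphenyl α-diazo ketones into the C–H bond next to the ether oxygen, which gives chroman-4-ones. Ring C closes as a six-membered ring by 1,6-insertion through the array C3, C4, C4a, C8a, O1, C2; a five-membered alternative does not exist because the fifth atom is the oxygen itself. The new stereocentre C3 is formed without control on purpose (achiral catalyst), since it lies α to the C4 ketone and is set in step 13. The step needs chemoselectivity for the methyl C–H bond over 1,2-hydride shift, over ylide formation at O1 followed by methyl shift, over insertion into ring B substituents and over intermolecular cyclopropanation of the vinyl group; this should be secured by the C4 carbonyl (no β-hydrogen on C3), by the poor migrating ability of methyl, by silyl ethers that carry no O–C–H bond, by the out-of-plane methoxy group held close to the carbenoid, and by slow addition at high dilution.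

Step 13
Reactants: 18 the racemic isoflavanone of step 12
Product: 19 (3R,4R)-3-{2,4-bis[(tert-butyldimethylsilyl)oxy]-5-(2-methylbut-3-en-2-yl)phenyl}-7-[(tert-butyldimethylsilyl)oxy]-8-{3-[(tert-butyldimethylsilyl)oxy]-3-methylbutyl}chroman-4-ol (3-aryl and 4-OH cis)
Conditions: RuCl[(R,R)-TsDPEN](p-cymene) (2 mol %), HCO2H–Et3N (5:2), EtOAc, 40 °C
Reagents that add atoms: none
Why: Noyori–Ikariya asymmetric transfer hydrogenation with dynamic kinetic resolution: Et3N equilibrates the two C3 epimers through the enol, the (R,R)-configured divalent ruthenium catalyst should reduce the (3R)-ketone faster and deliver hydride to C4 on the face opposite the C3 aryl group, so that C3 (R) and C4 (R, cis) are set together.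

Step 14
Reactants: 19 the (3R,4R)-cis alcohol of step 13
Product: 20 (3R)-3-{2,4-bis[(tert-butyldimethylsilyl)oxy]-5-(2-methylbut-3-en-2-yl)phenyl}-7-[(tert-butyldimethylsilyl)oxy]-8-{3-[(tert-butyldimethylsilyl)oxy]-3-methylbutyl}chroman
Conditions: Et3SiH, BF3·OEt2, CH2Cl2, −78 °C
Reagents that add atoms: none
Why: Ionic hydrogenation of a benzylic alcohol: BF3·OEt2 should ionise the C4–OH to a cation stabilised by O1 and the C7 silyloxy group, Et3SiH delivers hydride to C4, and C3 is not involved, the aprotic Lewis acid at low temperature being chosen so that any isoflav-3-ene formed cannot be reprotonated.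

Step 15
Reactants: 20 the tetrasilylated (3R)-isoflavan of step 14
Product: 21 (3R)-3-[2,4-dihydroxy-5-(2-methylbut-3-en-2-yl)phenyl]-8-(3-hydroxy-3-methylbutyl)chroman-7-ol (target)
Conditions: TBAF, THF, 0 to 50 °C, argon; aq. NH4Cl
Reagents that add atoms: none
Why: Fluoride-mediated cleavage of all four silyl ethers under non-acidic conditions, which avoids acid-induced cyclisation of the tertiary alcohol onto O7 or of the 4'-phenol onto the 1,1-dimethylallyl group and leaves C3 untouched.

Compound list
1 | 1-(2,4-dihydroxyphenyl)ethan-1-one | CC(=O)c1ccc(O)cc1O | starting material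
2 | 1-(2,4-dihydroxy-3-iodophenyl)ethan-1-one | CC(=O)c1ccc(O)c(I)c1O | intermediate
3 | 1-[4-(benzyloxy)-2-hydroxy-3-iodophenyl]ethan-1-one | CC(=O)c1ccc(OCc2ccccc2)c(I)c1O | intermediate (not isolated)
4 | 1-[4-(benzyloxy)-3-iodo-2-methoxyphenyl]ethan-1-one | CC(=O)c1ccc(OCc2ccccc2)c(I)c1OC | intermediate
5 | 2-methylbut-3-yn-2-ol | CC(C)(O)C#C | starting material
6 | 1-[4-(benzyloxy)-3-(3-hydroxy-3-methylbut-1-yn-1-yl)-2-methoxyphenyl]ethan-1-one | CC(=O)c1ccc(OCc2ccccc2)c(C#CC(C)(C)O)c1OC | intermediate
7 | 1-[4-hydroxy-3-(3-hydroxy-3-methylbutyl)-2-methoxyphenyl]ethan-1-one | CC(=O)c1ccc(O)c(CCC(C)(C)O)c1OC | intermediate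
8 | 1-{4-[(tert-butyldimethylsilyl)oxy]-3-{3-[(tert-butyldimethylsilyl)oxy]-3-methylbutyl}-2-methoxyphenyl}ethan-1-one | CC(=O)c1ccc(O[Si](C)(C)C(C)(C)C)c(CCC(C)(C)O[Si](C)(C)C(C)(C)C)c1OC | intermediate
9 | 3-[(tert-butyldimethylsilyl)oxy]phenol | CC(C)(C)[Si](C)(C)Oc1cccc(O)c1 | starting material
10 | 3-methylbut-2-en-1-ol | CC(C)=CCO | starting material
11 | tert-butyldimethyl{3-[(3-methylbut-2-en-1-yl)oxy]phenoxy}silane | CC(C)=CCOc1cccc(O[Si](C)(C)C(C)(C)C)c1 | intermediate
12 | 3-[(tert-butyldimethylsilyl)oxy]-6-(2-methylbut-3-en-2-yl)cyclohexa-2,4-dien-1-one | O=C1C=C(O[Si](C)(C)C(C)(C)C)C=CC1C(C)(C)C=C | intermediate (not isolated)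
13 | 5-[(tert-butyldimethylsilyl)oxy]-2-(2-methylbut-3-en-2-yl)phenol | C=CC(C)(C)c1ccc(O[Si](C)(C)C(C)(C)C)cc1O | intermediate
14 | 2,4-bis[(tert-butyldimethylsilyl)oxy]-1-(2-methylbut-3-en-2-yl)benzene | C=CC(C)(C)c1ccc(O[Si](C)(C)C(C)(C)C)cc1O[Si](C)(C)C(C)(C)C | intermediate
15 | 1-bromo-2,4-bis[(tert-butyldimethylsilyl)oxy]-5-(2-methylbut-3-en-2-yl)benzene | C=CC(C)(C)c1cc(Br)c(O[Si](C)(C)C(C)(C)C)cc1O[Si](C)(C)C(C)(C)C | intermediate
16 | 2-{2,4-bis[(tert-butyldimethylsilyl)oxy]-5-(2-methylbut-3-en-2-yl)phenyl}-1-{4-[(tert-butyldimethylsilyl)oxy]-3-{3-[(tert-butyldimethylsilyl)oxy]-3-methylbutyl}-2-methoxyphenyl}ethan-1-one | C=CC(C)(C)c1cc(CC(=O)c2ccc(O[Si](C)(C)C(C)(C)C)c(CCC(C)(C)O[Si](C)(C)C(C)(C)C)c2OC)c(O[Si](C)(C)C(C)(C)C)cc1O[Si](C)(C)C(C)(C)C | intermediate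
17 | 2-diazo derivative of 16 (diazo group on the carbon between the carbonyl and ring B) | C=CC(C)(C)c1cc(C(=[N+]=[N-])C(=O)c2ccc(O[Si](C)(C)C(C)(C)C)c(CCC(C)(C)O[Si](C)(C)C(C)(C)C)c2OC)c(O[Si](C)(C)C(C)(C)C)cc1O[Si](C)(C)C(C)(C)C | intermediate
18 | rac-3-{2,4-bis[(tert-butyldimethylsilyl)oxy]-5-(2-methylbut-3-en-2-yl)phenyl}-7-[(tert-butyldimethylsilyl)oxy]-8-{3-[(tert-butyldimethylsilyl)oxy]-3-methylbutyl}chroman-4-one | C=CC(C)(C)c1cc(C2COc3c(C2=O)ccc(O[Si](C)(C)C(C)(C)C)c3CCC(C)(C)O[Si](C)(C)C(C)(C)C)c(O[Si](C)(C)C(C)(C)C)cc1O[Si](C)(C)C(C)(C)C | intermediate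
19 | (3R,4R)-3-{2,4-bis[(tert-butyldimethylsilyl)oxy]-5-(2-methylbut-3-en-2-yl)phenyl}-7-[(tert-butyldimethylsilyl)oxy]-8-{3-[(tert-butyldimethylsilyl)oxy]-3-methylbutyl}chroman-4-ol (3,4-cis) | C=CC(C)(C)c1cc([C@@H]2COc3c(ccc(O[Si](C)(C)C(C)(C)C)c3CCC(C)(C)O[Si](C)(C)C(C)(C)C)[C@@H]2O)c(O[Si](C)(C)C(C)(C)C)cc1O[Si](C)(C)C(C)(C)C | intermediate
20 | (3R)-3-{2,4-bis[(tert-butyldimethylsilyl)oxy]-5-(2-methylbut-3-en-2-yl)phenyl}-7-[(tert-butyldimethylsilyl)oxy]-8-{3-[(tert-butyldimethylsilyl)oxy]-3-methylbutyl}chroman | C=CC(C)(C)c1cc([C@@H]2COc3c(ccc(O[Si](C)(C)C(C)(C)C)c3CCC(C)(C)O[Si](C)(C)C(C)(C)C)C2)c(O[Si](C)(C)C(C)(C)C)cc1O[Si](C)(C)C(C)(C)C | intermediate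
21 | (3R)-3-[2,4-dihydroxy-5-(2-methylbut-3-en-2-yl)phenyl]-8-(3-hydroxy-3-methylbutyl)chroman-7-ol | C=CC(C)(C)c1cc([C@@H]2COc3c(ccc(O)c3CCC(C)(C)O)C2)c(O)cc1O | target

Total step count: 15. Longest linear sequence: 11 steps (steps 1–5, then 10–15); the ring B branch (steps 6–9) joins at step 10.

Steps most likely to fail

Step 12. The carbenoid may be diverted by attack of the O1 lone pair (oxonium ylide, then methyl shift or demethylation to a benzofuranone), by dimerisation, or by intermolecular cyclopropanation of the vinyl group, so that insertion into the primary C–H bond does not win. Fallback, from 16 back to 18: BCl3 in CH2Cl2 at −78 °C should cleave only the methyl ether ortho to the carbonyl (chelation control) and give 2-{2,4-bis[(tert-butyldimethylsilyl)oxy]-5-(2-methylbut-3-en-2-yl)phenyl}-1-{4-[(tert-butyldimethylsilyl)oxy]-3-{3-[(tert-butyldimethylsilyl)oxy]-3-methylbutyl}-2-hydroxyphenyl}ethan-1-one F1. Heating F1 with paraformaldehyde and Et2NH in EtOH (Mannich reaction, amine elimination, oxa-Michael closure) should then give isoflavanone 18, from which steps 13–15 follow unchanged.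

Step 7. The allyl group may migrate to the carbon between the two oxygens, and the ortho-allyl phenol may rearrange further (abnormal Claisen) or cyclise to a dihydrobenzofuran on prolonged heating. Fallback, from 9 back to 14, with no sigmatropic step: silylation of 9 (TBSCl, imidazole) gives 1,3-bis[(tert-butyldimethylsilyl)oxy]benzene F2. Bromination with NBS gives 1-bromo-2,4-bis[(tert-butyldimethylsilyl)oxy]benzene F3. A γ-selective Suzuki–Miyaura coupling of F3 with 3-methylbut-2-enylboronic acid pinacol ester (Pd(OAc)2, bulky biaryl phosphine, K3PO4, THF–H2O) should attach the allyl unit through its tertiary carbon and give 14 with the regiochemistry fixed by the bromide; step 9 then follows.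

Step 14. The C4 cation may lose the C3 proton to give the isoflav-3-ene (loss of material and, on reprotonation, of configuration), may be captured by the 2'-silyloxy oxygen, or the tertiary silyl ether may ionise. Fallback, from 19 back to 21, using the oxygen capture on purpose: BF3·OEt2 without silane (CH2Cl2, −78 to −40 °C) should close the cis-fused (6aR,11aR)-pterocarpan F4, in which the 2'-oxygen is bonded to C4 and the 2'-silyl group is lost. Dissolving-metal cleavage of the benzylic C–O bond of F4 (Li, NH3–THF, −78 °C, NH4Cl quench), which does not reduce the isolated vinyl group, should give the (3R)-isoflavan with a free 2'-hydroxyl and three remaining silyl ethers F5. TBAF as in step 15 then gives 21.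

Further compounds
F1 | step 12 | 2-{2,4-bis[(tert-butyldimethylsilyl)oxy]-5-(2-methylbut-3-en-2-yl)phenyl}-1-{4-[(tert-butyldimethylsilyl)oxy]-3-{3-[(tert-butyldimethylsilyl)oxy]-3-methylbutyl}-2-hydroxyphenyl}ethan-1-one | C=CC(C)(C)c1cc(CC(=O)c2ccc(O[Si](C)(C)C(C)(C)C)c(CCC(C)(C)O[Si](C)(C)C(C)(C)C)c2O)c(O[Si](C)(C)C(C)(C)C)cc1O[Si](C)(C)C(C)(C)C
F2 | step 7 | 1,3-bis[(tert-butyldimethylsilyl)oxy]benzene | CC(C)(C)[Si](C)(C)Oc1cccc(O[Si](C)(C)C(C)(C)C)c1
F3 | step 7 | 1-bromo-2,4-bis[(tert-butyldimethylsilyl)oxy]benzene | CC(C)(C)[Si](C)(C)Oc1ccc(Br)c(O[Si](C)(C)C(C)(C)C)c1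
F4 | step 14 | (6aR,11aR)-cis-pterocarpan from 19 (2'-oxygen bonded to C4; silyl ethers kept on O7, the tertiary oxygen and O4') | C=CC(C)(C)c1cc2[C@@H]3COc4c(ccc(O[Si](C)(C)C(C)(C)C)c4CCC(C)(C)O[Si](C)(C)C(C)(C)C)[C@@H]3Oc2cc1O[Si](C)(C)C(C)(C)C
F5 | step 14 | (3R)-isoflavan with free 2'-hydroxyl and silyl ethers on O7, the tertiary oxygen and O4' | C=CC(C)(C)c1cc([C@@H]2COc3c(ccc(O[Si](C)(C)C(C)(C)C)c3CCC(C)(C)O[Si](C)(C)C(C)(C)C)C2)c(O)cc1O[Si](C)(C)C(C)(C)C
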